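**Retrosynthetic overview**

1. Target 13 is a (2S)-flavanone. Flavanone numbering is used for rings A and C (O1, C2, C3, C4, C4a, C5–C8, C8a) and chromanone numbering for ring B (the 8-hydroxy-2,2-dimethylchroman-4-one unit, joined through its C6 to C2). The last operation is hydrogenolysis of three benzyl ethers.
2. Key disconnection: ring C is opened at C2–C3 and C4–C4a. Forward, this is a cationic [4+2] annulation between the O-aryl oxocarbenium ion C2=O1(+)–C8a=C4a and ethoxyacetylene as a ketene-level C3–C4 unit, with a chiral counter-anion setting C2.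
3. Enabling feature: O1 is an aryl ether oxygen of a phloroglucinol ring A. C4a is therefore ortho to O1 and ortho/para to the C5 and C7 oxygens (very nucleophilic, and equivalent to C8 before closure), while C2 is a benzylic, acetal-level carbon between O1 and ring B.
4. The cation precursor is the racemic O-aryl O-pivaloyl acetal 9, made from ring-B aldehyde 6 and 3,5-bis(benzyloxy)phenol 7 (O1–C2 bond).
5. Ring order: the pyranone ring of ring B first (Kabbe condensation), ring A is bought, ring C is closed last in the key step.

Key step: step 6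

Remark (assumption): the sense of induction of the chiral acid in step 6 cannot be predicted with certainty. It is assumed that one antipode of the catalyst (both are accessible from (R)- and (S)-BINOL) directs the alkyne to the Si face of the cation; that antipode is chosen in a first screen and used.

**Route**

Step 1
Reactants: 1 1-(2,3-dihydroxyphenyl)ethan-1-one (2',3'-dihydroxyacetophenone); 2 acetone
Product: 3 8-hydroxy-2,2-dimethylchroman-4-one
Conditions: pyrrolidine (30 mol %), acetone (5 equiv), MeOH, 60 °C, N2
Reagents that add atoms: none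
Why: Kabbe condensation: pyrrolidine-mediated aldol condensation of the acetyl group with acetone should give the β,β-dimethyl enone, which the 2'-hydroxyl closes by oxa-Michael addition, while the 3'-hydroxyl cannot reach the enone and stays free.

Step 2
Reactants: 3 8-hydroxy-2,2-dimethylchroman-4-one
Product: 4 8-(benzyloxy)-2,2-dimethylchroman-4-one
Conditions: BnBr (1.1 equiv), K2CO3 (1.5 equiv), DMF, 25 °C
Reagents that add atoms: benzyl bromide, BrCc1ccccc1
Why: Williamson ether synthesis on the only phenol, with a base too weak to alkylate the ketone α-carbon.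

Step 3
Reactants: 4 8-(benzyloxy)-2,2-dimethylchroman-4-one
Product: 5 8-(benzyloxy)-6-bromo-2,2-dimethylchroman-4-one
Conditions: NBS (1.05 equiv), MeCN, 0 → 25 °C, dark
Reagents that add atoms: N-bromosuccinimide, O=C1CCC(=O)N1Br
Why: Electrophilic aromatic bromination: C6 is para to the ring oxygen and meta to the carbonyl-bearing carbon, whereas C5 and C7 are ortho and para to that carbon and are deactivated, and the polar, non-radical conditions should spare the benzylic and α-keto C–H bonds.

Step 4
Reactants: 5 8-(benzyloxy)-6-bromo-2,2-dimethylchroman-4-one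
Product: 6 8-(benzyloxy)-2,2-dimethyl-4-oxochroman-6-carbaldehyde
Conditions: Pd(OAc)2 (1 mol %), di(1-adamantyl)-n-butylphosphine (3 mol %), TMEDA (1.0 equiv), CO/H2 (1:1, 5 bar), toluene, 100 °C
Reagents that add atoms: carbon monoxide, [C-]#[O+]
Why: Palladium-catalysed reductive carbonylation (formylation) of an aryl bromide with synthesis gas, by oxidative addition, CO insertion and hydrogenolysis of the acyl–palladium bond, under which the ketone and the benzyl ether should be inert.

Step 5
Reactants: 6 8-(benzyloxy)-2,2-dimethyl-4-oxochroman-6-carbaldehyde; 7 3,5-bis(benzyloxy)phenol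
Product: 9 [3,5-bis(benzyloxy)phenoxy][8-(benzyloxy)-2,2-dimethyl-4-oxochroman-6-yl]methyl pivalate (racemic), via α-chloro pivalate 8 (not isolated)
Conditions: pivaloyl chloride (1.2 equiv), ZnCl2 (2 mol %), CH2Cl2, 0 → 25 °C; evaporate; then 7 (1.0 equiv), Cs2CO3 (1.5 equiv), MeCN, 0 → 25 °C; purification on Et3N-deactivated silica
Reagents that add atoms: pivaloyl chloride, CC(C)(C)C(=O)Cl
Why: Zinc-chloride-catalysed addition of the acyl chloride across the aldehyde C=O should give the α-chloroalkyl ester, and O-alkylation of the cesium phenoxide at that carbon (acyloxyalkylation of a phenol) forms the O1–C2 bond; the bulky pivaloyl group disfavours acyl transfer to the phenoxide, and the new stereocentre is racemic and is erased in step 6.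

Step 6
Reactants: 9 [3,5-bis(benzyloxy)phenoxy][8-(benzyloxy)-2,2-dimethyl-4-oxochroman-6-yl]methyl pivalate (racemic); 10 ethoxyacetylene
Product: 12 (2S)-5,7-bis(benzyloxy)-2-[8-(benzyloxy)-2,2-dimethyl-4-oxochroman-6-yl]chroman-4-one, via 4-ethoxy-2H-chromene 11 (not isolated)
Conditions: chiral imidodiphosphorimidate Brønsted acid (IDPi: two 3,3'-bis[3,5-bis(trifluoromethyl)phenyl]-1,1'-bi-2-naphthol phosphorus units joined through N–H, each phosphorus carrying an N-triflyl imide; antipode as in the remark; 5 mol %), 10 (3 equiv, slow addition), toluene/CH2Cl2, −78 → −50 °C; then 1 M aq HCl, THF, 0 °C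
Reagents that add atoms: water, O
Why: Proposed new method: the acid should ionize 9 by loss of pivalic acid to a contact ion pair of the O-aryl oxocarbenium ion C2=O1(+)–C8a=C4a with the chiral anion, ethoxyacetylene adds through its CH carbon to C2 (C2–C3 bond), the O-ethyl ketenium ion so formed is captured at C4 by C4a (C4–C4a bond), and loss of the proton returns the acid. The closest known reaction types are the Lewis-acid-promoted oxa-Povarov [4+2] annulation of O-aryl oxocarbenium ions with alkenes, the Povarov reaction of N-aryl iminium ions under chiral counter-anion control, and the capture of ketenium or keteniminium ions from siloxyalkynes or ynamides by arenes; their union with an ynol ether on an O-aryl oxocarbenium ion under enantiocontrol is the new element. Ring C closes by a six-membered Friedel–Crafts attack of C4a on the sp carbon C4 (6-exo-dig with respect to the C4=O π bond, the C3=C4 double bond staying inside the ring) to give enol ether 11, which the acidic work-up hydrolyses to the ketone. C2 is set in the C2–C3 bond formation, where the confined chiral anion blocks one face of the planar cation so that the alkyne adds to the Si face (O1 > aryl > H) and gives (2S); ionization erases the stereocentre of racemic 9, so the step is enantioconvergent. The step needs ionization toward the O-aryl cation, closure on ring A and not on ring B, and one regiochemistry: the pivalate is the far better leaving group, C4a lies ortho to O1 and ortho/para to the two benzyloxy groups whereas the ortho carbons of ring B are deactivated by the chromanone carbonyl, and the two ortho positions of the 3,5-bis(benzyloxy)phenoxy ring are equivalent.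

Step 7
Reactants: 12 (2S)-5,7-bis(benzyloxy)-2-[8-(benzyloxy)-2,2-dimethyl-4-oxochroman-6-yl]chroman-4-one
Product: 13 (2S)-5,7-dihydroxy-2-(8-hydroxy-2,2-dimethyl-4-oxochroman-6-yl)chroman-4-one
Conditions: H2 (1 atm), 10% Pd/C, EtOAc/MeOH, 25 °C, stopped after uptake of 3 equiv
Reagents that add atoms: none
Why: Hydrogenolysis of aryl benzyl ethers over palladium under neutral conditions, which avoids the base- or acid-induced ring opening to the chalcone that would racemize C2.

**Compound list**

1 | 1-(2,3-dihydroxyphenyl)ethan-1-one | CC(=O)c1cccc(O)c1O | starting material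
2 | acetone | CC(C)=O | starting material
3 | 8-hydroxy-2,2-dimethylchroman-4-one | CC1(C)CC(=O)c2cccc(O)c2O1 | intermediate
4 | 8-(benzyloxy)-2,2-dimethylchroman-4-one | CC1(C)CC(=O)c2cccc(OCc3ccccc3)c2O1 | intermediate
5 | 8-(benzyloxy)-6-bromo-2,2-dimethylchroman-4-one | CC1(C)CC(=O)c2cc(Br)cc(OCc3ccccc3)c2O1 | intermediate
6 | 8-(benzyloxy)-2,2-dimethyl-4-oxochroman-6-carbaldehyde | CC1(C)CC(=O)c2cc(C=O)cc(OCc3ccccc3)c2O1 | intermediate
7 | 3,5-bis(benzyloxy)phenol | Oc1cc(OCc2ccccc2)cc(OCc2ccccc2)c1 | starting material
8 | chloro[8-(benzyloxy)-2,2-dimethyl-4-oxochroman-6-yl]methyl pivalate (racemic, not isolated) | CC1(C)CC(=O)c2cc(C(Cl)OC(=O)C(C)(C)C)cc(OCc3ccccc3)c2O1 | intermediate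
9 | [3,5-bis(benzyloxy)phenoxy][8-(benzyloxy)-2,2-dimethyl-4-oxochroman-6-yl]methyl pivalate (racemic) | CC1(C)CC(=O)c2cc(C(OC(=O)C(C)(C)C)Oc3cc(OCc4ccccc4)cc(OCc4ccccc4)c3)cc(OCc3ccccc3)c2O1 | intermediate
10 | ethoxyacetylene (ethyl ethynyl ether) | C#COCC | starting material
11 | 8-(benzyloxy)-6-[(2S)-5,7-bis(benzyloxy)-4-ethoxy-2H-chromen-2-yl]-2,2-dimethylchroman-4-one (not isolated) | CC1(C)CC(=O)c2cc([C@@H]3C=C(OCC)c4c(OCc5ccccc5)cc(OCc5ccccc5)cc4O3)cc(OCc3ccccc3)c2O1 | intermediate
12 | (2S)-5,7-bis(benzyloxy)-2-[8-(benzyloxy)-2,2-dimethyl-4-oxochroman-6-yl]chroman-4-one | CC1(C)CC(=O)c2cc([C@@H]3CC(=O)c4c(OCc5ccccc5)cc(OCc5ccccc5)cc4O3)cc(OCc3ccccc3)c2O1 | intermediate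
13 | (2S)-5,7-dihydroxy-2-(8-hydroxy-2,2-dimethyl-4-oxochroman-6-yl)chroman-4-one | CC1(C)CC(=O)c2cc([C@@H]3CC(=O)c4c(O)cc(O)cc4O3)cc(O)c2O1 | target

Total step count: 7
Longest linear sequence: 7 steps (1 → 3 → 4 → 5 → 6 → 9 → 12 → 13)

**Steps most likely to fail**

1. Step 6 (proposed new method). What may go wrong: poor facial discrimination in the ion pair, capture of the ketenium ion by the liberated pivalic acid before ring closure, or acid-induced oligomerization of the ynol ether. The fallback uses known chemistry, sets out from 5 and comes back at 12. Bromide 5 is converted by palladium-catalysed borylation with tetrahydroxydiboron (Pd(OAc)2, XPhos, KOAc, EtOH, 80 °C) into [8-(benzyloxy)-2,2-dimethyl-4-oxochroman-6-yl]boronic acid F1. Purchased 5,7-dihydroxy-4H-chromen-4-one F2 is benzylated (BnBr, K2CO3, DMF, 60 °C) to 5,7-bis(benzyloxy)-4H-chromen-4-one F3. Enantioselective conjugate addition of F1 to F3 (Pd(OCOCF3)2, tert-butyl-PyOX ligand of the antipode that gives the (2S) series, NH4PF6, H2O, 1,2-dichloroethane, 60 °C) should then give 12, with the C2–aryl bond formed under ligand control.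

2. Step 5. What may go wrong: acyl transfer from the α-chloro pivalate to the phenoxide, which returns the aldehyde, or C-alkylation of the ambident phenoxide. The fallback sets out from 6 and comes back at 12. Aldehyde 6 is converted with oxalyl chloride and catalytic triphenylphosphine oxide (CH2Cl2, 25 °C; the ketone is not touched) into 8-(benzyloxy)-6-(dichloromethyl)-2,2-dimethylchroman-4-one F4. Double displacement with the sodium salt of 7 (2 equiv, DMF, 25 °C) should give the symmetric diaryl acetal 8-(benzyloxy)-6-{bis[3,5-bis(benzyloxy)phenoxy]methyl}-2,2-dimethylchroman-4-one F5. F5 can ionize only by loss of one aryloxide, so under the conditions of step 6 it should enter the same oxocarbenium ion and give 12 by way of 11, with one equivalent of 7 recovered.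

3. Step 3. What may go wrong: bromination para to the benzyloxy group (C5) or α to the ketone in place of C6. The fallback sets out from 3 and comes back at 5; it replaces electronic control by steric control. Phenol 3 is O-borylated in the flask with pinacolborane and then C–H borylated ([Ir(OMe)(cod)]2, 4,4'-di-tert-butyl-2,2'-bipyridine, B2pin2, THF, 80 °C) at C6, the only ring C–H without an ortho substituent. Work-up should give 8-hydroxy-2,2-dimethyl-6-(4,4,5,5-tetramethyl-1,3,2-dioxaborolan-2-yl)chroman-4-one F6. Benzylation (BnBr, K2CO3, DMF) gives 8-(benzyloxy)-2,2-dimethyl-6-(4,4,5,5-tetramethyl-1,3,2-dioxaborolan-2-yl)chroman-4-one F7, and bromodeboronation (CuBr2, MeOH/H2O, 80 °C) should return 5.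

**Further compounds**

F1 | step 6 | [8-(benzyloxy)-2,2-dimethyl-4-oxochroman-6-yl]boronic acid | CC1(C)CC(=O)c2cc(B(O)O)cc(OCc3ccccc3)c2O1
F2 | step 6 | 5,7-dihydroxy-4H-chromen-4-one (purchased) | O=c1ccoc2cc(O)cc(O)c12
F3 | step 6 | 5,7-bis(benzyloxy)-4H-chromen-4-one | O=c1ccoc2cc(OCc3ccccc3)cc(OCc3ccccc3)c12
F4 | step 5 | 8-(benzyloxy)-6-(dichloromethyl)-2,2-dimethylchroman-4-one | CC1(C)CC(=O)c2cc(C(Cl)Cl)cc(OCc3ccccc3)c2O1
F5 | step 5 | 8-(benzyloxy)-6-{bis[3,5-bis(benzyloxy)phenoxy]methyl}-2,2-dimethylchroman-4-one | CC1(C)CC(=O)c2cc(C(Oc3cc(OCc4ccccc4)cc(OCc4ccccc4)c3)Oc3cc(OCc4ccccc4)cc(OCc4ccccc4)c3)cc(OCc3ccccc3)c2O1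
F6 | step 3 | 8-hydroxy-2,2-dimethyl-6-(4,4,5,5-tetramethyl-1,3,2-dioxaborolan-2-yl)chroman-4-one | CC1(C)CC(=O)c2cc(B3OC(C)(C)C(C)(C)O3)cc(O)c2O1
F7 | step 3 | 8-(benzyloxy)-2,2-dimethyl-6-(4,4,5,5-tetramethyl-1,3,2-dioxaborolan-2-yl)chroman-4-one | CC1(C)CC(=O)c2cc(B3OC(C)(C)C(C)(C)O3)cc(OCc3ccccc3)c2O1
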